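The flask held the same amounts of both substrates and gas as the earlier runs, but less precatalyst: 4.2 mM against 5.9 mM on Sunday and 9.2 mM on Monday.

| flask | left-handed substrate | right-handed substrate | gas | precatalyst | remark | time |
|---|---|---|---|---|---|---|
| Sunday's | 2.2 M | 2.2 M | 200 mM (held) | 5.9 mM | run made earlier |  |
| Monday's | 2.2 M | 2.2 M | 200 mM (held) | 9.2 mM | run made earlier |  |
| flask | 2.2 M | 2.2 M | 200 mM (held) | 4.2 mM |  | 6.0 h |

| run | time / h | right-handed substrate / % | left-handed substrate / % | left-handed product / % |
|---|---|---|---|---|
| Sunday's | 1.33 | 33.2 | 26.0 | 21.3 |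
| Sunday's | 2.50 | 14.9 | 7.6 | 38.8 |
| Sunday's | 4.00 | 2.2 | 0 | 47.2 |
| Sunday's | 5.00 | 0 | 0 | 50.0 |
| Sunday's | 6.00 | 0 | 0 | 49.6 |
| Monday's | 0.500 | 44.1 | 41.7 | 6.7 |
| Monday's | 1.50 | 28.0 | 18.2 | 27.5 |
| Monday's | 3.00 | 3.2 | 1.7 | 45.7 |
| Monday's | 4.00 | 0.1 | 2.1 | 49.5 |
| Monday's | 6.00 | 0 | 0 | 50.9 |

(each reading ± 1 percentage point)

- whether the excess of right-handed substrate over left-handed substrate among what is left of the two reaches 98% by 6.0 h (yes / no)
- the highest excess of right-handed substrate over left-handed substrate among what is left of the two up to 6.0 h

I worked in fractions of each charge; the readings count both charges together, so each charge starts at 0.5. I called the negative logarithm of the fraction of a charge left its depth. Sunday's readings at 2.50 h and Monday's at 1.50 h gave on average 1.65 for the selectivity factor, the left-handed depth divided by the right-handed depth at one moment. The logarithm of right-handed over left-handed left is then the factor minus one, times the right-handed depth. So the excess grows with depth, its top stands at the last moment, and 98.0% needs a depth of 7.07.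

How deep could the flask get? Sunday's readings put the right-handed depth at 1.21 at 2.50 h and its later growth at 1.28 h⁻¹, which I treated as a pseudo-first-order tail. In one extreme the flask keeps Sunday's clock, and I reckoned depth 5.67 and excess 95.1%. In the other its clock slows in proportion to precatalyst, giving depth 3.47 and excess 81.0%.

Monday's readings lay between these: its precatalyst stood 1.56 times Sunday's, its tail constant, as read, 1.45 h⁻¹ just 1.13 times. Both estimates fall short of the depth needed, so I answered no. Sunday's reading of 2.2% behind the tail is too scattered for finer placing, so I took the midpoint, depth 4.57, excess 90.2%.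

The forecast answered no, with a top of 90%, “still rising at the end”.

The flask gave no, with a top of 91.9%.

    precatalyst → catalyst (k = 0.0236 min⁻¹)
    gas ⇌ reagent, rate k2*(csat - [reagent]) (kL = 0.185 min⁻¹)
    reagent + catalyst + left-handed substrate → catalyst + left-handed product (k = 39.9 M⁻² min⁻¹)
    left-handed product ⇌ right-handed product (k = 0.146 min⁻¹)
    reagent + catalyst + right-handed substrate → catalyst + right-handed product (k = 22.6 M⁻² min⁻¹)

The flask kept 1.6% of its right-handed charge at 6.00 h, a depth of 4.13, between my extremes. My factor turns that rest into an excess of 87.3%, where the flask stood at 91.9%. The neighbouring flask, the same charge stopped at 1.5 h, kept 67% of its right-handed charge, and the factor gives it 12.9%. That neighbouring flask stood at 15.3%, with 49% of its left-handed charge left.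

The earlier runs and the new flask are calculated for substances that don't exist, and the scatter is random.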